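A direct plan would raise aldehyde A1 (2,3,4-trimethoxybenzaldehyde) to acetophenone A2 by two Dakin oxidations, a methylation, a formylation and a Fries acylation, would convert methyl gallate A3 to aldehyde A4, join A2 and A4 to chalcone A5, close ring C with I2/DMSO to flavone A6, cleave the 5-OMe with AlCl3 to 5-hydroxyflavone A7 and then hydrogenolyse the benzyl ethers. Its weakest steps would be:
- the stepwise oxygenation of ring A, because five steps would add only two oxygen atoms and an acetyl group to a benzene ring;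
- the mono-O-methylation of A3 at the 4-OH with limiting MeI, because it would rest on a small pKa difference and give mixtures;
- the AlCl3 cleavage of the 5-OMe of A6, because this late step would risk the benzyl ethers and the 6-OMe and would be needed only because that oxygen had been methylated earlier.

**Plan of the new route**
Ring A is cut at C5–C4a and C8–C8a: C5 to C8 with their four oxygens are the ring carbons of dimethyl squarate, and C4a=C8a is the C5=C6 bond of a 2-aryl-4H-pyran-4-one.
Ring B is bought, ring C (the pyranone) is made next and ring A last, by 4π opening of a pyranonyl cyclobutenone and 6π electrocyclization of the dienylketene.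
The enabling feature is the fully substituted ring A with 5-OH para to 8-OMe and the 6- and 7-OMe between them, which is the hydroquinone monoether pattern this ring expansion gives.
All ring A oxygens arrive in one piece, the 5-OH is born free from the ketene carbonyl, and the 4'-OMe is bought in place, so the three weak steps have no counterpart.

Key step: step 5

Assumption: 3,5-dihydroxy-4-methoxybenzoic acid, (E)-4-methoxybut-3-en-2-one and dimethyl squarate are taken as purchasable; TBS stands for tert-butyldimethylsilyl and TMP for the 2,2,6,6-tetramethylpiperidine residue.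

Step 1
Reactants: 1 3,5-dihydroxy-4-methoxybenzoic acid
Product: 3 3,5-bis(tert-butyldimethylsilyloxy)-4-methoxybenzoic acid, via silyl ester 2 (not isolated)
Conditions: TBSCl (3.5 equiv), imidazole (7 equiv), DMF, rt, 16 h; then AcOH–THF–H2O 3:1:1, rt, 2 h
Reagents that add atoms: tert-butyldimethylsilyl chloride, CC(C)(C)[Si](C)(C)Cl
Why: Exhaustive O-silylation followed by selective solvolysis of the labile silyl ester should leave both aryl silyl ethers, which are chosen because they tolerate enolates, amide bases and 135 °C, direct ortho-lithiation poorly and leave with fluoride at the end.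

Step 2
Reactants: 3 3,5-bis(tert-butyldimethylsilyloxy)-4-methoxybenzoic acid
Product: 4 3,5-bis(tert-butyldimethylsilyloxy)-4-methoxybenzoyl chloride
Conditions: (COCl)2 (1.3 equiv), DMF (cat.), CH2Cl2, 0 °C → rt, 2 h; evaporate, use crude
Reagents that add atoms: oxalyl chloride, O=C(Cl)C(=O)Cl
Why: Chlorination of the acid through the chloroiminium salt formed from DMF and oxalyl chloride (Vilsmeier-type activation) gives only gaseous by-products, and aryl silyl ethers should survive the short contact with HCl in CH2Cl2.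

Step 3
Reactants: 4 3,5-bis(tert-butyldimethylsilyloxy)-4-methoxybenzoyl chloride; 5 (E)-4-methoxybut-3-en-2-one
Product: 8 2-[3,5-bis(tert-butyldimethylsilyloxy)-4-methoxyphenyl]-4H-pyran-4-one, via lithium enolate 6 (not isolated), via enol-dione 7 (not isolated)
Conditions: 5 (2.2 equiv), LiN(SiMe3)2 (2.2 equiv), THF, −78 °C, 30 min; 4, −78 °C, 30 min; aq NH4Cl; crude in PhMe, CF3CO2H (0.3 equiv), rt, 12 h
Reagents that add atoms: none
Why: Crossed Claisen C-acylation of the kinetic lithium enolate by the acid chloride (the second equivalent of enolate takes up the acidic proton of the dione) is followed by acid-catalysed 6-endo oxa-Michael addition of the aryl ketone enol to the β-methoxy enone and loss of methanol, which closes ring C as the 4-pyranone.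

Step 4
Reactants: 8 2-[3,5-bis(tert-butyldimethylsilyloxy)-4-methoxyphenyl]-4H-pyran-4-one; 9 dimethyl squarate (3,4-dimethoxycyclobut-3-ene-1,2-dione)
Product: 12 racemic 4-{6-[3,5-bis(tert-butyldimethylsilyloxy)-4-methoxyphenyl]-4-oxo-4H-pyran-2-yl}-2,3,4-trimethoxycyclobut-2-en-1-one, via 6-lithiopyranone 10 (not isolated), via lithium alkoxide 11 (not isolated)
Conditions: lithium 2,2,6,6-tetramethylpiperidide (LiTMP, 1.15 equiv, from TMPH and n-BuLi), THF, −78 °C, 15 min; cannulate into 9 (1.3 equiv), THF, −78 °C, 30 min; MeOTf (1.5 equiv), −78 → −40 °C, 1 h; aq NaHCO3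
Reagents that add atoms: methyl trifluoromethanesulfonate, COS(=O)(=O)C(F)(F)F
Why: Deprotonative lithiation by the hindered amide should occur at C6, the most acidic ring C–H (bound to the ring oxygen and β to the carbonyl, as at C2 of chromones and C6 of uracils), and is followed by 1,2-addition to one of the two equivalent squarate carbonyls and O-methylation of the tertiary lithium alkoxide, which is far more nucleophilic than the pyranone carbonyl; the new quaternary carbon is racemic and is destroyed in step 5.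

Step 5
Reactants: 12 racemic 4-{6-[3,5-bis(tert-butyldimethylsilyloxy)-4-methoxyphenyl]-4-oxo-4H-pyran-2-yl}-2,3,4-trimethoxycyclobut-2-en-1-one
Product: 15 3',5'-bis(tert-butyldimethylsilyloxy)-5-hydroxy-4',6,7,8-tetramethoxyflavone, via dienylketene 13 (not isolated), via cyclohexadienone 14 (not isolated)
Conditions: degassed p-xylene (0.02 M), 135 °C, 2 h
Reagents that add atoms: none
Why: Heat should open the cyclobutenone by conrotatory 4π electrocyclic cleavage of the bond between the carbonyl carbon and the quaternary carbon to give dienylketene 13, which closes by thermal disrotatory 6π electrocyclization between the ketene carbon and C5 of the pyranone to dienone 14, and 14 enolizes at once because its C4a–H lies between two carbonyl groups. The closest known reaction type is the Moore rearrangement, the thermal ring expansion of squarate-derived 4-alkenyl-, 4-aryl- and 4-heteroaryl-4-alkoxycyclobutenones to hydroquinone monoethers and their annulated analogues. Ring A is closed by the 6π electrocyclization, which forms C5–C4a after C8–C8a was made in step 4, and no stereocenter remains because the quaternary carbon of 12 becomes aromatic C8 and the sp3 C4a of 14 is aromatized. The step needs torquoselectivity in the ring opening, and the donor methoxy group on the quaternary carbon is expected to rotate outward, which turns the pyranonyl group inward and next to the ketene. Regiochemistry is fixed by connectivity, since the ketene carbon can reach only C5 of the pyranone, the nucleophilic β-carbon of the enol ether O1–C6=C5, so the free hydroxyl must arise at C5 peri to the C4 carbonyl and the methoxylated carbon must become C8. The gain of aromaticity and the hydrogen bond from 5-OH to the C4 carbonyl should make the sequence irreversible.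

Step 6
Reactants: 15 3',5'-bis(tert-butyldimethylsilyloxy)-5-hydroxy-4',6,7,8-tetramethoxyflavone
Product: 16 Gardenin E (5,3',5'-trihydroxy-6,7,8,4'-tetramethoxyflavone)
Conditions: HF·pyridine (excess), THF–pyridine, 0 °C → rt, 3 h
Reagents that add atoms: none
Why: Fluoride-driven cleavage of the two aryl Si–O bonds (desilylation) runs under weakly acidic conditions that should leave the methyl ethers, the chelated 5-OH and the pyranone untouched, and the target is achiral so no stereocenter is involved.

**Compound list**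
1 | 3,5-dihydroxy-4-methoxybenzoic acid | COc1c(O)cc(C(=O)O)cc1O | starting material
2 | tert-butyldimethylsilyl 3,5-bis(tert-butyldimethylsilyloxy)-4-methoxybenzoate | COc1c(O[Si](C)(C)C(C)(C)C)cc(C(=O)O[Si](C)(C)C(C)(C)C)cc1O[Si](C)(C)C(C)(C)C | intermediate
3 | 3,5-bis(tert-butyldimethylsilyloxy)-4-methoxybenzoic acid | COc1c(O[Si](C)(C)C(C)(C)C)cc(C(=O)O)cc1O[Si](C)(C)C(C)(C)C | intermediate
4 | 3,5-bis(tert-butyldimethylsilyloxy)-4-methoxybenzoyl chloride | COc1c(O[Si](C)(C)C(C)(C)C)cc(C(=O)Cl)cc1O[Si](C)(C)C(C)(C)C | intermediate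
5 | (E)-4-methoxybut-3-en-2-one | CO/C=C/C(C)=O | starting material
6 | lithium (E)-4-methoxybuta-1,3-dien-2-olate | C=C([O-])/C=C/OC.[Li+] | intermediate
7 | (E)-1-[3,5-bis(tert-butyldimethylsilyloxy)-4-methoxyphenyl]-5-methoxypent-4-ene-1,3-dione (drawn as the diketone, present mainly as enol) | CO/C=C/C(=O)CC(=O)c1cc(O[Si](C)(C)C(C)(C)C)c(OC)c(O[Si](C)(C)C(C)(C)C)c1 | intermediate
8 | 2-[3,5-bis(tert-butyldimethylsilyloxy)-4-methoxyphenyl]-4H-pyran-4-one | COc1c(O[Si](C)(C)C(C)(C)C)cc(-c2cc(=O)cco2)cc1O[Si](C)(C)C(C)(C)C | intermediate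
9 | dimethyl squarate (3,4-dimethoxycyclobut-3-ene-1,2-dione) | COC1=C(OC)C(=O)C1=O | starting material
10 | 2-[3,5-bis(tert-butyldimethylsilyloxy)-4-methoxyphenyl]-6-lithio-4H-pyran-4-one | COc1c(O[Si](C)(C)C(C)(C)C)cc(-c2cc(=O)cc([Li])o2)cc1O[Si](C)(C)C(C)(C)C | intermediate
11 | lithium alkoxide of racemic 4-{6-[3,5-bis(tert-butyldimethylsilyloxy)-4-methoxyphenyl]-4-oxo-4H-pyran-2-yl}-4-hydroxy-2,3-dimethoxycyclobut-2-en-1-one | COC1=C(OC)C([O-])(c2cc(=O)cc(-c3cc(O[Si](C)(C)C(C)(C)C)c(OC)c(O[Si](C)(C)C(C)(C)C)c3)o2)C1=O.[Li+] | intermediate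
12 | racemic 4-{6-[3,5-bis(tert-butyldimethylsilyloxy)-4-methoxyphenyl]-4-oxo-4H-pyran-2-yl}-2,3,4-trimethoxycyclobut-2-en-1-one | COC1=C(OC)C(OC)(c2cc(=O)cc(-c3cc(O[Si](C)(C)C(C)(C)C)c(OC)c(O[Si](C)(C)C(C)(C)C)c3)o2)C1=O | intermediate
13 | (3Z)-4-{6-[3,5-bis(tert-butyldimethylsilyloxy)-4-methoxyphenyl]-4-oxo-4H-pyran-2-yl}-2,3,4-trimethoxybuta-1,3-dien-1-one (dienylketene) | O=C=C(OC)/C(OC)=C(OC)\c1cc(=O)cc(-c2cc(O[Si](C)(C)C(C)(C)C)c(OC)c(O[Si](C)(C)C(C)(C)C)c2)o1 | intermediate
14 | racemic 2-[3,5-bis(tert-butyldimethylsilyloxy)-4-methoxyphenyl]-6,7,8-trimethoxy-4aH-chromene-4,5-dione | COC1=C(OC)C(OC)=C2OC(c3cc(O[Si](C)(C)C(C)(C)C)c(OC)c(O[Si](C)(C)C(C)(C)C)c3)=CC(=O)C2C1=O | intermediate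
15 | 3',5'-bis(tert-butyldimethylsilyloxy)-5-hydroxy-4',6,7,8-tetramethoxyflavone | COc1c(O[Si](C)(C)C(C)(C)C)cc(-c2cc(=O)c3c(O)c(OC)c(OC)c(OC)c3o2)cc1O[Si](C)(C)C(C)(C)C | intermediate
16 | Gardenin E | COc1c(O)cc(-c2cc(=O)c3c(O)c(OC)c(OC)c(OC)c3o2)cc1O | target

**Step count and risks**
Total step count: 6. Longest linear sequence: 6 steps (1 → 16).

Steps most likely to fail:

1. Step 4. Metalation could take place next to the carbonyl (C3 or C5) in place of C6, the lithiated pyranone could add to unreacted 8, or MeOTf could methylate the pyranone carbonyl oxygen. The fallback sets out from 8 and comes back at 12. Compound 8 would be zincated at C6 with TMPZnCl·LiCl (THF, 25 °C), a base that metalates chromones next to the ring oxygen, and the zinc species quenched with I2 to give 2-[3,5-bis(tert-butyldimethylsilyloxy)-4-methoxyphenyl]-6-iodo-4H-pyran-4-one F1. Iodine–magnesium exchange with iPrMgCl·LiCl (THF, −78 °C) and addition to 9 would give the tertiary alcohol, racemic 4-{6-[3,5-bis(tert-butyldimethylsilyloxy)-4-methoxyphenyl]-4-oxo-4H-pyran-2-yl}-4-hydroxy-2,3-dimethoxycyclobut-2-en-1-one F2. O-methylation of F2 with MeI, Ag2O and K2CO3 in MeCN would return to the route at 12.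

2. Step 5. The methoxy group could rotate inward in the ring opening, or closure onto the cross-conjugated pyranone double bond could be slow, so that the ketene is consumed by dimerization or by traces of water. The fallback sets out from 4 and comes back at 16, closing ring C last. Acetophenone A2 (made as in the direct plan) would be converted to its dilithio derivative with LiN(SiMe3)2 (3 equiv, THF, −78 °C) and C-acylated by 4 to give 1-[3,5-bis(tert-butyldimethylsilyloxy)-4-methoxyphenyl]-3-(2-hydroxy-3,4,5,6-tetramethoxyphenyl)propane-1,3-dione F3. AcOH with catalytic H2SO4 at 95 °C would cyclodehydrate F3 with loss of both silyl groups to 3',5'-dihydroxy-4',5,6,7,8-pentamethoxyflavone F4. Chelation-controlled cleavage of the 5-OMe of F4 with AlCl3 in MeCN, then dilute HCl, would give 16.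

3. Step 3. The enolate could be acylated on oxygen or twice, and silyl groups could be lost during the acid cyclization. The fallback sets out from 4 and comes back at 8. Acid chloride 4 would acylate the lithium enolate of acetone (LiN(SiMe3)2, THF, −78 °C) to give 1-[3,5-bis(tert-butyldimethylsilyloxy)-4-methoxyphenyl]butane-1,3-dione F5. Its dianion (LiN(iPr)2, 2.2 equiv, THF, −78 → 0 °C) would be formylated at the terminal methyl with ethyl formate to give 5-[3,5-bis(tert-butyldimethylsilyloxy)-4-methoxyphenyl]-3,5-dioxopentanal F6. Catalytic CF3CO2H in PhMe would cyclodehydrate F6 to 8.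

**Further compounds**
F1 | step 4 | 2-[3,5-bis(tert-butyldimethylsilyloxy)-4-methoxyphenyl]-6-iodo-4H-pyran-4-one | COc1c(O[Si](C)(C)C(C)(C)C)cc(-c2cc(=O)cc(I)o2)cc1O[Si](C)(C)C(C)(C)C
F2 | step 4 | racemic 4-{6-[3,5-bis(tert-butyldimethylsilyloxy)-4-methoxyphenyl]-4-oxo-4H-pyran-2-yl}-4-hydroxy-2,3-dimethoxycyclobut-2-en-1-one | COC1=C(OC)C(O)(c2cc(=O)cc(-c3cc(O[Si](C)(C)C(C)(C)C)c(OC)c(O[Si](C)(C)C(C)(C)C)c3)o2)C1=O
F3 | step 5 | 1-[3,5-bis(tert-butyldimethylsilyloxy)-4-methoxyphenyl]-3-(2-hydroxy-3,4,5,6-tetramethoxyphenyl)propane-1,3-dione | COc1c(O[Si](C)(C)C(C)(C)C)cc(C(=O)CC(=O)c2c(O)c(OC)c(OC)c(OC)c2OC)cc1O[Si](C)(C)C(C)(C)C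
F4 | step 5 | 3',5'-dihydroxy-4',5,6,7,8-pentamethoxyflavone | COc1c(O)cc(-c2cc(=O)c3c(OC)c(OC)c(OC)c(OC)c3o2)cc1O
F5 | step 3 | 1-[3,5-bis(tert-butyldimethylsilyloxy)-4-methoxyphenyl]butane-1,3-dione | CC(=O)CC(=O)c1cc(O[Si](C)(C)C(C)(C)C)c(OC)c(O[Si](C)(C)C(C)(C)C)c1
F6 | step 3 | 5-[3,5-bis(tert-butyldimethylsilyloxy)-4-methoxyphenyl]-3,5-dioxopentanal | O=CCC(=O)CC(=O)c1cc(O[Si](C)(C)C(C)(C)C)c(OC)c(O[Si](C)(C)C(C)(C)C)c1
A1 | direct plan | 2,3,4-trimethoxybenzaldehyde | COc1ccc(C=O)c(OC)c1OC
A2 | direct plan | 1-(2-hydroxy-3,4,5,6-tetramethoxyphenyl)ethan-1-one | CC(=O)c1c(O)c(OC)c(OC)c(OC)c1OC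
A3 | direct plan | methyl gallate | COC(=O)c1cc(O)c(O)c(O)c1
A4 | direct plan | 3,5-bis(benzyloxy)-4-methoxybenzaldehyde | O=Cc1cc(OCc2ccccc2)c(OC)c(OCc2ccccc2)c1
A5 | direct plan | (E)-3-[3,5-bis(benzyloxy)-4-methoxyphenyl]-1-(2-hydroxy-3,4,5,6-tetramethoxyphenyl)prop-2-en-1-one | COc1c(OCc2ccccc2)cc(/C=C/C(=O)c2c(O)c(OC)c(OC)c(OC)c2OC)cc1OCc1ccccc1
A6 | direct plan | 3',5'-bis(benzyloxy)-4',5,6,7,8-pentamethoxyflavone | COc1c(OCc2ccccc2)cc(-c2cc(=O)c3c(OC)c(OC)c(OC)c(OC)c3o2)cc1OCc1ccccc1
A7 | direct plan | 3',5'-bis(benzyloxy)-5-hydroxy-4',6,7,8-tetramethoxyflavone | COc1c(OCc2ccccc2)cc(-c2cc(=O)c3c(O)c(OC)c(OC)c(OC)c3o2)cc1OCc1ccccc1
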